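**Plan**

- Labdane numbering: ring A = C1–C5 and C10 (OH on C2 and C3, gem-dimethyl C4); ring B = C5–C10 (C7=C8, methyl on C8); side chain C11–C15 on C9 (methyl on C13, ester C15); angular methyl on C10.
- Enabling feature: C10 is a methyl-bearing quaternary carbon para to C7 across ring B and C8 carries the second methyl, so ring B is a 2,4-dimethylphenol (oxygen on C7) dearomatised at its para carbon; ring B therefore enters as the arene.
- Cuts, in retrosynthetic order: acetonide; H9 with C7=C8 (allylic transposition from a C7 carbinol); C9–C11 (conjugate addition of a C11–C15 zinc reagent); the C2–O and C3–O bonds (dihydroxylation); C1–C10 (allylic dearomatisation, closes ring A); C2–C3 (vinyl Grignard); the two C4–methyl bonds, back to (2,4-dimethylphenyl)acetonitrile.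
- Forward: the arene (ring B) is tethered, ring A is closed onto C10, the diol is installed and protected, the side chain is joined at C9, and the dienone is reduced arm by arm to the C7=C8 olefin.
- Stereochemistry: C10 from the chiral ligand; C2/C3 from OsO4 attack anti to the axial methyls on C4 and C10; C5 from α-face hydrogenation; C9 by 1,3-transfer from the C7 carbinol through an allylic diazene; C13 from alkaloid-catalysed desymmetrisation of 3-methylglutaric anhydride.

Key step: step 8

Assumption: (DHQD)2AQN in step 11 is taken to give the configuration drawn; if the sense of induction is opposite, the pseudoenantiomeric (DHQ)2AQN is used and nothing else changes. The ligand in step 8 is used as the enantiomer that delivers the drawn configuration.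

**Route**

Step 1
Reactants: 1 (2,4-dimethylphenyl)acetonitrile
Product: 2 2-(2,4-dimethylphenyl)-2-methylpropanenitrile
Conditions: NaH (2.4 equiv), MeI (2.6 equiv), THF, 0 °C → rt
Reagents that add atoms: iodomethane CI
Why: Double C-methylation of the benzylic nitrile anion (enolate-type alkylation) should stop cleanly at the quaternary carbon, which becomes C4 with its two methyl groups.

Step 2
Reactants: 2 2-(2,4-dimethylphenyl)-2-methylpropanenitrile
Product: 3 2-(5-bromo-2,4-dimethylphenyl)-2-methylpropanenitrile
Conditions: Br2 (1.05 equiv), FeBr3 (5 mol%), CH2Cl2, 0 °C, dark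
Reagents that add atoms: bromine BrBr
Why: Electrophilic aromatic bromination should go to the position ortho to one methyl and para to the other (future C7), because the site between the methyls and the site beside the tertiary group are more hindered and less activated.

Step 3
Reactants: 3 2-(5-bromo-2,4-dimethylphenyl)-2-methylpropanenitrile
Product: 5 2-(5-hydroxy-2,4-dimethylphenyl)-2-methylpropanenitrile, via aryl pinacol boronate 4 (not isolated)
Conditions: B2pin2, PdCl2(dppf) (3 mol%), KOAc, 1,4-dioxane, 90 °C; then 30% H2O2, aq. NaOH, THF, 0 °C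
Reagents that add atoms: bis(pinacolato)diboron CC1(C)OB(OC1(C)C)B1OC(C)(C)C(C)(C)O1; hydrogen peroxide OO
Why: Miyaura borylation of the aryl bromide followed by oxidation of the C–B bond in the same flask (1,2-aryl shift to oxygen) should give the phenol, the short cold peroxide treatment leaving the hindered tertiary nitrile untouched.

Step 4
Reactants: 5 2-(5-hydroxy-2,4-dimethylphenyl)-2-methylpropanenitrile
Product: 6 2-(2-chloro-3-hydroxy-4,6-dimethylphenyl)-2-methylpropanenitrile
Conditions: SO2Cl2 (1.05 equiv), 2,2,6,6-tetramethylpiperidine (5 mol%), toluene, 0 °C → rt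
Reagents that add atoms: sulfuryl chloride ClS(Cl)(=O)=O
Why: Amine-catalysed electrophilic ortho-chlorination of the phenol can only go to C6, the single unsubstituted position ortho or para to the hydroxyl.

Step 5
Reactants: 6 2-(2-chloro-3-hydroxy-4,6-dimethylphenyl)-2-methylpropanenitrile
Product: 8 2-(2-chloro-3-hydroxy-4,6-dimethylphenyl)-2-methylpropanal, via N-aluminio aldimine 7 (not isolated)
Conditions: i-Bu2AlH (3 equiv), CH2Cl2/toluene, −78 → 0 °C; then 1 M HCl, 0 °C
Reagents that add atoms: water O
Why: Partial hydride reduction of the nitrile stops at the N-aluminio aldimine, which is hydrolysed only on acidic work-up, so the non-enolisable aldehyde should form without over-reduction (one equivalent of hydride is consumed by the phenol).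

Step 6
Reactants: 8 2-(2-chloro-3-hydroxy-4,6-dimethylphenyl)-2-methylpropanal; 9 vinylmagnesium bromide
Product: 10 rac-2-chloro-3-(3-hydroxy-2-methylpent-4-en-2-yl)-4,6-dimethylphenol
Conditions: 9 (3 equiv), THF, −78 → 0 °C; aq. NH4Cl
Reagents that add atoms: none
Why: Grignard 1,2-addition to a non-enolisable neopentyl aldehyde; the carbinol centre (C3) is left racemic on purpose because it is erased on ionisation in step 8.

Step 7
Reactants: 10 rac-2-chloro-3-(3-hydroxy-2-methylpent-4-en-2-yl)-4,6-dimethylphenol
Product: 12 rac-methyl [4-(2-chloro-3-hydroxy-4,6-dimethylphenyl)-4-methylpent-1-en-3-yl] carbonate, via bis(methyl carbonate) 11 (not isolated)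
Conditions: LiN(SiMe3)2 (2.2 equiv), THF, −78 °C; ClCO2Me (2.5 equiv), −78 → 0 °C; then MeOH, K2CO3, 0 °C
Reagents that add atoms: methyl chloroformate COC(=O)Cl
Why: O-acylation of the dilithium alkoxide/phenoxide gives the bis-carbonate, and base-catalysed methanolysis (transesterification) should then cleave only the far more labile aryl carbonate, whose leaving group is a 2-chlorophenoxide, sparing the hindered secondary allylic carbonate.

Step 8
Reactants: 12 rac-methyl [4-(2-chloro-3-hydroxy-4,6-dimethylphenyl)-4-methylpent-1-en-3-yl] carbonate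
Product: 13 (4aR)-1-chloro-3,4a,8,8-tetramethyl-5,8-dihydronaphthalen-2(4aH)-one (6-chloro cross-conjugated dienone; ring A closed; C10 R)
Conditions: Pd2(dba)3·CHCl3 (2.5 mol%), trans-N,N′-bis[2-(diphenylphosphino)benzoyl]cyclohexane-1,2-diamine (7.5 mol%) as the enantiomer that leads to (4aR)-13, degassed CH2Cl2 (0.01 M), 25 → 40 °C
Reagents that add atoms: none
Why: Proposed new method: zerovalent palladium ionises the allylic carbonate (loss of CO2 and methoxide, which deprotonates the chlorophenol) and the phenolate attacks the CH2 terminus C1 of the π-allyl through its para carbon C10, on the face opposite palladium, to form C1–C10. The closest known reaction types are the palladium- and iridium-catalysed intramolecular asymmetric allylic dearomatisations of para-tethered phenols to spirocyclohexadienones and the base-mediated para-alkylation of phenolates; new here is the meta tether, which gives a fused ring with the whole allyl unit inside it. Ring A closes in a six-membered endo mode (C10, C5, C4 and the three allyl carbons) that needs the anti π-allyl isomer, reached by η3–η1–η3 equilibration, while the syn isomer is a resting state without exit because C4 is quaternary (no β-hydride) and attack at C3 would make a four-membered ring. The only new stereocentre, C10, is controlled by the chiral ligand: the two diastereomeric π-allyl complexes from racemic 12 interconvert through the η1 form at C1, and the chiral pocket selects the one whose tether presents the required face of the arene, so both enantiomers of 12 should converge. The step needs para-C- over ortho-C- and O-alkylation: chlorine blocks and deactivates C6, the only other ring carbon within reach, the meta relationship makes intramolecular O-allylation geometrically impossible, and intermolecular O-allylation is reversible and held back by high dilution. The C10 methyl forbids rearomatisation, and relief of strain at the crowded junction between the 2,6-disubstituted arene carbon and quaternary C4 adds driving force.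

Step 9
Reactants: 13 (4aR)-1-chloro-3,4a,8,8-tetramethyl-5,8-dihydronaphthalen-2(4aH)-one
Product: 14 (4aR,6R,7S)-1-chloro-6,7-dihydroxy-3,4a,8,8-tetramethyl-5,6,7,8-tetrahydronaphthalen-2(4aH)-one (2α,3α-diol)
Conditions: OsO4 (2 mol%), NMO (1.5 equiv), acetone/H2O, rt
Reagents that add atoms: N-methylmorpholine N-oxide C[N+]1([O-])CCOCC1; water O
Why: Catalytic OsO4 syn-dihydroxylation is chemoselective for the only electron-rich olefin (both dienone double bonds are electron-poor and highly substituted) and should approach C2=C3 anti to the two axial β-methyls on C10 and C4, setting the 2α,3α-cis-diol.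

Step 10
Reactants: 14 (4aR,6R,7S)-1-chloro-6,7-dihydroxy-3,4a,8,8-tetramethyl-5,6,7,8-tetrahydronaphthalen-2(4aH)-one
Product: 15 2α,3α-O-isopropylidene derivative of 14 (acetonide dienone)
Conditions: 2,2-dimethoxypropane, PPTS (cat.), CH2Cl2, rt
Reagents that add atoms: 2,2-dimethoxypropane COC(C)(C)OC
Why: Acid-catalysed transketalisation of the cis-1,2-diol to the five-membered acetonide, under acid mild enough to avoid dienone–phenol rearrangement.

Step 11
Reactants: 16 3-methylglutaric anhydride
Product: 17 (S)-5-methoxy-3-methyl-5-oxopentanoic acid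
Conditions: MeOH (10 equiv), (DHQD)2AQN (10 mol%), Et2O, −40 °C
Reagents that add atoms: methanol CO
Why: Alkaloid-catalysed enantioselective methanolysis (desymmetrisation) of the prochiral anhydride: the catalyst selects one of the two enantiotopic carbonyl groups and thereby sets C13.

Step 12
Reactants: 17 (S)-5-methoxy-3-methyl-5-oxopentanoic acid
Product: 18 methyl (S)-5-hydroxy-3-methylpentanoate
Conditions: BH3·SMe2 (1.1 equiv), THF, −10 °C → rt; aqueous work-up, used crude
Reagents that add atoms: none
Why: Chemoselective borane reduction of a carboxylic acid (via the acyloxyborane) in the presence of a methyl ester, which leaves C13 untouched.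

Step 13
Reactants: 18 methyl (S)-5-hydroxy-3-methylpentanoate
Product: 19 methyl (R)-5-iodo-3-methylpentanoate
Conditions: I2, PPh3, imidazole, CH2Cl2, 0 °C → rt
Reagents that add atoms: iodine II
Why: Appel-type iodination converts the primary alcohol to the iodide by SN2 displacement of the alkoxyphosphonium ion (the descriptor changes only because of priority rules).

Step 14
Reactants: 15 acetonide dienone; 19 methyl (R)-5-iodo-3-methylpentanoate
Product: 21 methyl (13S)-6-chloro-2α,3α-isopropylidenedioxy-7-(trimethylsilyloxy)-9βH-labda-5,7-dien-15-oate, via alkylzinc iodide 20 (not isolated)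
Conditions: 19, Zn dust (activated with BrCH2CH2Br and TMSCl), THF, 40 °C; then 15, CuBr·SMe2 (20 mol%), TMSCl (3 equiv), HMPA (3 equiv), THF, −30 → 0 °C; Et3N quench
Reagents that add atoms: zinc [Zn] (in 20 only); chlorotrimethylsilane C[Si](C)(C)Cl
Why: Zinc inserts into the primary C–I bond without touching the ester, and the copper-catalysed, TMSCl/HMPA-accelerated conjugate addition should deliver the chain to C9, the only β-carbon that bears hydrogen (C5 is fully substituted), with trapping of the enolate as the silyl enol ether; attack is expected anti to the C10 methyl, but this C9 configuration is erased in step 15.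

Step 15
Reactants: 21 methyl (13S)-6-chloro-2α,3α-isopropylidenedioxy-7-(trimethylsilyloxy)-9βH-labda-5,7-dien-15-oate
Product: 22 methyl (13S)-6-chloro-2α,3α-isopropylidenedioxy-7-oxolabda-5,8-dien-15-oate
Conditions: Pd(OAc)2 (1.1 equiv), MeCN, rt → 40 °C
Reagents that add atoms: none
Why: Saegusa–Ito oxidation: divalent palladium forms the C8 palladium enolate and syn β-hydride elimination of H9 should restore the C8=C9 enone, now tetrasubstituted and carrying the side chain.

Step 16
Reactants: 22 methyl (13S)-6-chloro-2α,3α-isopropylidenedioxy-7-oxolabda-5,8-dien-15-oate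
Product: 23 methyl (13S)-2α,3α-isopropylidenedioxy-7-oxolabd-8-en-15-oate
Conditions: H2 (1 atm), 10% Pd/C, Et3N (1.5 equiv), EtOAc, rt
Reagents that add atoms: none
Why: Heterogeneous hydrogenation with hydrogenolysis of the activated vinylic C–Cl bond should saturate the C5=C6 arm while the more hindered tetrasubstituted C8=C9 enone survives, hydrogen reaching C5 from the α-face, opposite the syn-axial methyls on C4 and C10, to give the trans ring fusion.

Step 17
Reactants: 23 methyl (13S)-2α,3α-isopropylidenedioxy-7-oxolabd-8-en-15-oate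
Product: 24 methyl (13S)-7β-hydroxy-2α,3α-isopropylidenedioxylabd-8-en-15-oate
Conditions: NaBH4, CeCl3·7H2O, MeOH, −40 °C
Reagents that add atoms: none
Why: Luche 1,2-reduction: the small cerium-activated hydride should add axially to C7 from the α-face of the half-chair enone, giving the pseudo-equatorial 7β-allylic alcohol and leaving the ester alone.

Step 18
Reactants: 24 methyl (13S)-7β-hydroxy-2α,3α-isopropylidenedioxylabd-8-en-15-oate
Product: 27 methyl (13S)-2α,3α-isopropylidenedioxylabd-7-en-15-oate, via N-allyl sulfonylhydrazide 25 (not isolated), via allylic diazene 26 (not isolated)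
Conditions: 2-nitrobenzenesulfonylhydrazide, PPh3, DEAD, N-methylmorpholine, −30 °C → rt
Reagents that add atoms: 2-nitrobenzenesulfonylhydrazide NNS(=O)(=O)c1ccccc1[N+](=O)[O-] (nitrogen and sulfur in 25 and 26 only; none remain in 27)
Why: Reductive 1,3-transposition of an allylic alcohol through a monoalkyl diazene: Mitsunobu displacement inverts C7 (nitrogen on the α-face), sulfinate loss gives the diazene, and the concerted retro-ene loss of N2 transfers hydrogen suprafacially to the α-face of C9 while the olefin moves to C7=C8, so the C7 carbinol configuration fixes C9.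

Step 19
Reactants: 27 methyl (13S)-2α,3α-isopropylidenedioxylabd-7-en-15-oate
Product: 28 methyl (13S)-2α,3α-dihydroxylabd-7-en-15-oate (CNP0574074.1)
Conditions: AcOH/H2O (4:1), 40 °C
Reagents that add atoms: none
Why: Mild aqueous acid hydrolysis of the acetonide, under which the methyl ester and the trisubstituted olefin should be stable.

**Compound list**

1 | (2,4-dimethylphenyl)acetonitrile | N#CCc1ccc(C)cc1C | starting material
2 | 2-(2,4-dimethylphenyl)-2-methylpropanenitrile | CC(C)(C#N)c1ccc(C)cc1C | intermediate
3 | 2-(5-bromo-2,4-dimethylphenyl)-2-methylpropanenitrile | CC(C)(C#N)c1cc(Br)c(C)cc1C | intermediate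
4 | 2-[2,4-dimethyl-5-(4,4,5,5-tetramethyl-1,3,2-dioxaborolan-2-yl)phenyl]-2-methylpropanenitrile | CC(C)(C#N)c1cc(B2OC(C)(C)C(C)(C)O2)c(C)cc1C | intermediate (not isolated)
5 | 2-(5-hydroxy-2,4-dimethylphenyl)-2-methylpropanenitrile | CC(C)(C#N)c1cc(O)c(C)cc1C | intermediate
6 | 2-(2-chloro-3-hydroxy-4,6-dimethylphenyl)-2-methylpropanenitrile | CC(C)(C#N)c1c(Cl)c(O)c(C)cc1C | intermediate
7 | 2-(2-chloro-3-hydroxy-4,6-dimethylphenyl)-2-methylpropan-1-imine (present as its N-aluminium derivative) | CC(C)(C=N)c1c(Cl)c(O)c(C)cc1C | intermediate (not isolated)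
8 | 2-(2-chloro-3-hydroxy-4,6-dimethylphenyl)-2-methylpropanal | CC(C)(C=O)c1c(Cl)c(O)c(C)cc1C | intermediate
9 | vinylmagnesium bromide | C=C[Mg]Br | starting material
10 | rac-2-chloro-3-(3-hydroxy-2-methylpent-4-en-2-yl)-4,6-dimethylphenol | C=CC(O)C(C)(C)c1c(Cl)c(O)c(C)cc1C | intermediate
11 | rac-methyl [4-{2-chloro-3-[(methoxycarbonyl)oxy]-4,6-dimethylphenyl}-4-methylpent-1-en-3-yl] carbonate | C=CC(OC(=O)OC)C(C)(C)c1c(Cl)c(OC(=O)OC)c(C)cc1C | intermediate (not isolated)
12 | rac-methyl [4-(2-chloro-3-hydroxy-4,6-dimethylphenyl)-4-methylpent-1-en-3-yl] carbonate | C=CC(OC(=O)OC)C(C)(C)c1c(Cl)c(O)c(C)cc1C | intermediate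
13 | (4aR)-1-chloro-3,4a,8,8-tetramethyl-5,8-dihydronaphthalen-2(4aH)-one | ClC1=C2C(C)(C)C=CC[C@]2(C)C=C(C)C1=O | intermediate
14 | (4aR,6R,7S)-1-chloro-6,7-dihydroxy-3,4a,8,8-tetramethyl-5,6,7,8-tetrahydronaphthalen-2(4aH)-one | ClC1=C2C(C)(C)[C@H](O)[C@H](O)C[C@]2(C)C=C(C)C1=O | intermediate
15 | 2α,3α-O-isopropylidene derivative (acetonide) of 14 | ClC1=C2C(C)(C)[C@@H]3OC(C)(C)O[C@@H]3C[C@]2(C)C=C(C)C1=O | intermediate
16 | 3-methylglutaric anhydride | CC1CC(=O)OC(=O)C1 | starting material
17 | (S)-5-methoxy-3-methyl-5-oxopentanoic acid | COC(=O)C[C@@H](C)CC(=O)O | intermediate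
18 | methyl (S)-5-hydroxy-3-methylpentanoate | COC(=O)C[C@@H](C)CCO | intermediate
19 | methyl (R)-5-iodo-3-methylpentanoate | COC(=O)C[C@@H](C)CCI | intermediate
20 | [(3R)-5-methoxy-3-methyl-5-oxopentyl]zinc iodide | COC(=O)C[C@@H](C)CC[Zn]I | intermediate (not isolated)
21 | methyl (13S)-6-chloro-2α,3α-isopropylidenedioxy-7-(trimethylsilyloxy)-9βH-labda-5,7-dien-15-oate (side chain α on C9) | COC(=O)C[C@@H](C)CC[C@@H]1C(C)=C(O[Si](C)(C)C)C(Cl)=C2C(C)(C)[C@@H]3OC(C)(C)O[C@@H]3C[C@]12C | intermediate
22 | methyl (13S)-6-chloro-2α,3α-isopropylidenedioxy-7-oxolabda-5,8-dien-15-oate | COC(=O)C[C@@H](C)CCC1=C(C)C(=O)C(Cl)=C2C(C)(C)[C@@H]3OC(C)(C)O[C@@H]3C[C@]12C | intermediate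
23 | methyl (13S)-2α,3α-isopropylidenedioxy-7-oxolabd-8-en-15-oate (5α-H) | COC(=O)C[C@@H](C)CCC1=C(C)C(=O)C[C@H]2C(C)(C)[C@@H]3OC(C)(C)O[C@@H]3C[C@]12C | intermediate
24 | methyl (13S)-7β-hydroxy-2α,3α-isopropylidenedioxylabd-8-en-15-oate | COC(=O)C[C@@H](C)CCC1=C(C)[C@@H](O)C[C@H]2C(C)(C)[C@@H]3OC(C)(C)O[C@@H]3C[C@]12C | intermediate
25 | methyl (13S)-7α-[1-(2-nitrophenylsulfonyl)hydrazinyl]-2α,3α-isopropylidenedioxylabd-8-en-15-oate | COC(=O)C[C@@H](C)CCC1=C(C)[C@H](N(N)S(=O)(=O)c4ccccc4[N+](=O)[O-])C[C@H]2C(C)(C)[C@@H]3OC(C)(C)O[C@@H]3C[C@]12C | intermediate (not isolated)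
26 | methyl (13S)-7α-diazenyl-2α,3α-isopropylidenedioxylabd-8-en-15-oate | COC(=O)C[C@@H](C)CCC1=C(C)[C@H](N=N)C[C@H]2C(C)(C)[C@@H]3OC(C)(C)O[C@@H]3C[C@]12C | intermediate (not isolated)
27 | methyl (13S)-2α,3α-isopropylidenedioxylabd-7-en-15-oate | COC(=O)C[C@@H](C)CC[C@H]1C(C)=CC[C@H]2C(C)(C)[C@@H]3OC(C)(C)O[C@@H]3C[C@]12C | intermediate
28 | methyl (13S)-2α,3α-dihydroxylabd-7-en-15-oate = methyl (3S)-5-[(1S,4aR,6S,7R,8aR)-6,7-dihydroxy-2,5,5,8a-tetramethyl-1,4,4a,5,6,7,8,8a-octahydronaphthalen-1-yl]-3-methylpentanoate | COC(=O)C[C@@H](C)CC[C@H]1C(C)=CC[C@H]2C(C)(C)[C@H](O)[C@H](O)C[C@]12C | target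

**Step count and risks**

Total steps: 19. Longest linear sequence: 16 (steps 1–10 and 14–19); the side-chain branch is steps 11–13.

Steps most likely to fail:

1. Step 8 (the step labelled as a new method). The π-allyl complex may stay in the unreactive syn form so that intermolecular O-allylation and oligomerisation take over, C-alkylation may be diverted to C6, or the ligand may discriminate the two arene faces poorly. The fallback uses known chemistry, sets out from aldehyde 8 and returns at 13. Z-selective Still–Gennari olefination of 8 (methyl bis(2,2,2-trifluoroethyl)phosphonoacetate, KN(SiMe3)2, 18-crown-6, THF, −78 °C) would give methyl (2Z)-4-(2-chloro-3-hydroxy-4,6-dimethylphenyl)-4-methylpent-2-enoate F1. Reduction with i-Bu2AlH would give the Z-allylic alcohol 2-chloro-3-[(3Z)-5-hydroxy-2-methylpent-3-en-2-yl]-4,6-dimethylphenol F2. PPh3/N-chlorosuccinimide would convert it into the Z-allylic chloride 2-chloro-3-[(3Z)-5-chloro-2-methylpent-3-en-2-yl]-4,6-dimethylphenol F3. KOt-Bu in t-BuOH/THF would then effect the classical base-mediated intramolecular para-C-alkylation of the phenolate (SN2 at the allylic carbon; the cis olefin allows six-ring closure) to the racemic dienone F4. F4 would be resolved by preparative chromatography on a chiral stationary phase to give 13.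

2. Step 14. Conjugate addition at C9, a β-carbon next to quaternary C10 on an α-methyl enone, may be too slow for the zinc–copper reagent, or electron transfer from copper may reduce the chloro-dienone instead. The fallback sets out from 15 and 19 and returns at 21. A Giese radical addition (Bu3SnH added slowly, AIBN, benzene, 80 °C) of the primary alkyl radical from 19 to C9 of 15 would give the ketone methyl (13S)-6-chloro-2α,3α-isopropylidenedioxy-7-oxo-9βH-labd-5-en-15-oate F5 (C8 epimers). Silylation with TMSOTf/Et3N, which can only enolise towards C8, would then give 21.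

3. Step 18. Mitsunobu displacement at the hindered, easily ionised allylic C7 may give elimination to a diene or lose stereospecificity, so that the C9 configuration is not relayed. The fallback sets out from 24 and returns at 27. Formylation (acetic formic anhydride, pyridine) would give the formate methyl (13S)-7β-formyloxy-2α,3α-isopropylidenedioxylabd-8-en-15-oate F6. Palladium-catalysed hydrogenolysis of this allylic formate (Pd(OAc)2, PBu3, THF, reflux) proceeds by ionisation anti to the formate, which places palladium on the α-face, then decarboxylation to a palladium hydride. Hydride delivery from the metal to the more substituted terminus C9 on the α-face should give 27 directly.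

Further compounds
F1 | step 8 | methyl (2Z)-4-(2-chloro-3-hydroxy-4,6-dimethylphenyl)-4-methylpent-2-enoate | COC(=O)/C=C\C(C)(C)c1c(Cl)c(O)c(C)cc1C
F2 | step 8 | 2-chloro-3-[(3Z)-5-hydroxy-2-methylpent-3-en-2-yl]-4,6-dimethylphenol | OC/C=C\C(C)(C)c1c(Cl)c(O)c(C)cc1C
F3 | step 8 | 2-chloro-3-[(3Z)-5-chloro-2-methylpent-3-en-2-yl]-4,6-dimethylphenol | ClC/C=C\C(C)(C)c1c(Cl)c(O)c(C)cc1C
F4 | step 8 | rac-1-chloro-3,4a,8,8-tetramethyl-5,8-dihydronaphthalen-2(4aH)-one | ClC1=C2C(C)(C)C=CCC2(C)C=C(C)C1=O
F5 | step 14 | methyl (13S)-6-chloro-2α,3α-isopropylidenedioxy-7-oxo-9βH-labd-5-en-15-oate (C8 epimers) | COC(=O)C[C@@H](C)CC[C@@H]1C(C)C(=O)C(Cl)=C2C(C)(C)[C@@H]3OC(C)(C)O[C@@H]3C[C@]12C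
F6 | step 18 | methyl (13S)-7β-formyloxy-2α,3α-isopropylidenedioxylabd-8-en-15-oate | COC(=O)C[C@@H](C)CCC1=C(C)[C@@H](OC=O)C[C@H]2C(C)(C)[C@@H]3OC(C)(C)O[C@@H]3C[C@]12C
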